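## Retrosynthetic overview

1. The building blocks are resveratrol triacetate (1) and sinapyl alcohol (2); both are achiral and commercial, and together they contain every carbon of the target.
2. The stilbene half is prepared without any C–C bond formation: 1 → free 4'-phenol 3 → o-quinone 4.
3. Key disconnection: both C–O bonds of the 1,4-dioxane ring are cut back to heterodiene 4 and alkene 2. In the forward direction, one catalytic enantioselective oxa-[4+2] gives 5 and sets both stereocentres.
4. The dioxane is the only ring formed; all three arene rings are carried in from 1 and 2.
5. Last disconnection: the two aryl acetates, 5 → target (6).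

Assumption: reagents, catalysts and the enzyme are named but not numbered.
Assumption: the TRIP enantiomer that gives the (2R,3R) series is chosen by trial; the facial sense of a new reaction cannot be known in advance, and the first run settles the choice.

## Route

Step 1
Reactants: 1, resveratrol triacetate [(E)-3,5,4'-triacetoxystilbene]
Product: 3, 3,5-di-O-acetylresveratrol [(E)-5-(4-hydroxystyryl)-1,3-phenylene diacetate]
Conditions: Novozym 435 (immobilised Candida antarctica lipase B), n-BuOH (4 equiv), t-BuOMe, 40 °C; stop at mono-deacetylation
Reagents that add atoms: none
Why: Lipase-catalysed alcoholysis (transesterification to butyl acetate) selects the unhindered 4'-acetate at the end of the molecule over the two meta-acetates, freeing only the phenol needed for oxidation; no stereocentre is involved.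

Step 2
Reactants: 3, 3,5-di-O-acetylresveratrol
Product: 4, (E)-4-[2-(3,5-diacetoxyphenyl)ethenyl]-1,2-benzoquinone (used at once as a cold CH2Cl2 solution, not stored)
Conditions: IBX (1.1 equiv), DMF, 0 °C → rt, 1 h; dilute with cold CH2Cl2, wash with cold pH 7 buffer, dry
Reagents that add atoms: IBX, 2-iodoxybenzoic acid, OI1(=O)OC(=O)c2ccccc12 (donates one O atom)
Why: Iodine(V) ortho-oxygenation of a phenol to the o-quinone delivers oxygen intramolecularly from the iodine-bound phenoxide to the ortho carbon; both ortho positions are equivalent, so one quinone forms, and the acetates and stilbene alkene are inert to IBX.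

Step 3
Reactants: 4, the o-quinone from Step 2; 2, sinapyl alcohol [(E)-4-(3-hydroxyprop-1-enyl)-2,6-dimethoxyphenol] (1.5 equiv)
Product: 5, 5-[(E)-2-[(2R,3R)-3-(4-hydroxy-3,5-dimethoxyphenyl)-2-(hydroxymethyl)-2,3-dihydro-1,4-benzodioxin-6-yl]ethenyl]-1,3-phenylene diacetate, trans
Conditions: TRIP [3,3'-bis(2,4,6-triisopropylphenyl)-BINOL hydrogen phosphate] (10 mol %, the antipode that furnishes 2R,3R), 4 Å MS, CH2Cl2/PhMe 1:1, −60 → −30 °C, slow addition of 4, dark, Ar
Reagents that add atoms: none
Why: Proposed new method: a chiral-phosphoric-acid-catalysed enantioselective inverse-electron-demand oxa-Diels–Alder of an o-quinone with an (E)-4-hydroxycinnamyl alcohol, reasoned as follows: the P–OH hydrogen-bonds the more basic quinone carbonyl (the one vinylogously conjugated to the styryl group), which makes the other oxygen (para to the styryl group) the electrophilic terminus, while the P=O holds the allylic OH of 2, so the CH2OH-bearing alkene carbon of the electron-rich p-hydroxystyrene attacks that oxygen through one enantioface inside the chiral pocket (sets C2, R, and the target regiochemistry); the resulting p-quinone methide/phosphate ion pair is then closed by the adjacent catechol OH in a chair-like 6-exo oxa-1,6-addition with aryl and CH2OH trans (sets C3, R; the E-alkene geometry is conserved and acid-reversible closure corrects any cis isomer without touching C2); the closest known reaction types are the racemic thermal o-quinone/propenylbenzene hetero-Diels–Alder and the Ag2CO3 biomimetic catechol/cinnamyl alcohol coupling, and chiral-phosphoric-acid-catalysed [3+2]/[4+2] annulations of hydroxystyrenes with quinones, quinone imines and o-quinone methides.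

Step 4
Reactants: 5, 3,5-di-O-acetyl derivative of the target
Product: 6, 5-[(E)-2-[(2R,3R)-3-(4-hydroxy-3,5-dimethoxyphenyl)-2-(hydroxymethyl)-2,3-dihydro-1,4-benzodioxin-6-yl]ethenyl]benzene-1,3-diol
Conditions: NH4OAc (10 equiv), MeOH/H2O 4:1, rt, Ar
Reagents that add atoms: none
Why: Neutral solvolysis of aryl acetates (activated phenyl esters) frees the two resorcinol OH groups without base strong enough to open the p-hydroxybenzyl aryl ether through a quinone methide, so both stereocentres and the E-stilbene are untouched.

## Compound list

1 | resveratrol triacetate, (E)-3,5,4'-triacetoxystilbene | CC(=O)Oc1ccc(/C=C/c2cc(OC(C)=O)cc(OC(C)=O)c2)cc1 | starting material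
2 | sinapyl alcohol, (E)-4-(3-hydroxyprop-1-enyl)-2,6-dimethoxyphenol | COc1cc(/C=C/CO)cc(OC)c1O | starting material
3 | 3,5-di-O-acetylresveratrol | CC(=O)Oc1cc(/C=C/c2ccc(O)cc2)cc(OC(C)=O)c1 | intermediate
4 | (E)-4-[2-(3,5-diacetoxyphenyl)ethenyl]-1,2-benzoquinone | CC(=O)Oc1cc(/C=C/C2=CC(=O)C(=O)C=C2)cc(OC(C)=O)c1 | intermediate
5 | 3,5-di-O-acetyl derivative of the target, (2R,3R)-trans | COc1cc([C@H]2Oc3cc(/C=C/c4cc(OC(C)=O)cc(OC(C)=O)c4)ccc3O[C@@H]2CO)cc(OC)c1O | intermediate
6 | 5-[(E)-2-[(2R,3R)-3-(4-hydroxy-3,5-dimethoxyphenyl)-2-(hydroxymethyl)-2,3-dihydro-1,4-benzodioxin-6-yl]ethenyl]benzene-1,3-diol, (2R,3R)-trans | COc1cc([C@H]2Oc3cc(/C=C/c4cc(O)cc(O)c4)ccc3O[C@@H]2CO)cc(OC)c1O | target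

## Step count and risks

Total steps: 4. Longest linear sequence: 4 (1 → 3 → 4 → 5 → 6); 2 is used as purchased.

Steps most likely to fail:

1. **Step 3 (proposed new asymmetric oxa-[4+2]).** Risks are a racemic background reaction (redox exchange between 4 and the syringyl phenol giving radical coupling, or uncatalysed cycloaddition), attack at a quinone ring carbon giving a dihydrobenzofuran, the other regioisomer, or low ee. Fallback with known chemistry: build the dioxane one C–O bond at a time.
   - Shi epoxidation (fructose-derived ketone/Oxone, still metal-free) of bis-TBS-protected 2, using the ketone enantiomer that gives the (2S,3S)-epoxide.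
   - Phenoxide opening at the benzylic carbon by 4-(allyloxy)-3-hydroxybenzaldehyde (inversion), then Pd(0) deallylation.
   - Intramolecular Mitsunobu etherification at the secondary carbinol (second inversion, giving the trans ring).
   - Horner–Wadsworth–Emmons olefination with a 3,5-bis(silyloxy)benzylphosphonate, then desilylation.

2. **Step 2 (IBX phenol → o-quinone).** Risks are over-oxidation or decomposition of the styryl o-quinone, and residual acid carried into Step 3. Fallback: reach 4 by two-electron oxidation of a catechol instead of oxygen-atom transfer. Start from commercial piceatannol, mask the catechol as its cyclic phenylboronate, acetylate the resorcinol OH groups and release the catechol. Oxidise it with NaIO4 on silica in CH2Cl2 and filter straight into Step 3. This also bypasses Step 1.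

3. **Step 1 (lipase regioselectivity).** Risks are over-deacetylation or a mixture of diacetates. Fallback: assemble 3 by C–C bond formation instead of selective deprotection, by Mizoroki–Heck coupling of 4-iodophenol with 3,5-diacetoxystyrene. The styrene comes from 3,5-dihydroxybenzaldehyde by acetylation and Wittig methylenation.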